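## The problem

Compound 22 is a flavan-3-ol dimer in which C4 of a 5-deoxy upper unit (benzo ring A, catechol ring B, pyran ring C) is bonded to C6 of (+)-catechin (benzo ring D, catechol ring E, pyran ring F). Of its five stereocentres, (2R,3S) in ring F are those of natural (+)-catechin and can be bought. The three in ring C are (2R,3R,4S), with ring B at C2, the hydroxyl at C3 and ring D at C4 all on one face. The ring F centres lie many bonds away across the C4–C6 aryl axis and cannot be trusted to direct ring C, so upper C2 has to be set by a reagent; once set, C2 can control C4 and C3 through the half-chair of ring C. The interflavan bond must go to C6 although C8 is the more reactive carbon of ring D, so C8 needs a blocking group and C6 a handle. The free compound (eight phenols, two secondary alcohols) is oxidised by air, opens at C2 through quinone methides in base and ionises at the benzylic C2–O1 and C4–aryl bonds in acid, so all skeletal work belongs on a fully protected form that one mild step can unmask. The feature that makes the key step possible is that upper C4 carries two aryl groups (ring A and ring D) next to C3, while C2 is bonded to O1 of ring A: C3=C4 can be an alkene between an O1-bound 1-arylallyl group and a 1,1-diarylethene carbon, which is the product of a ring-closing olefin metathesis that closes ring C.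

## Retrosynthesis

**22 from 21.** The last cut removes eight O–benzyl bonds and the C8–Br bond of the all-cis dimer 21. Benzyl is used on every oxygen, including the lower 3-OH, so that one hydrogenolysis frees all ten hydroxyls and removes the bromine; a silyl ether on the lower 3-OH would cost a separate fluoride step. The forward reaction must be neutral (amine-buffered) because the product is acid- and base-sensitive.

**21 from 17 via 20 and 19.** The C3–O bond and the C4–H bond of ring C are removed to give the 4-aryl-flav-3-ene 17, whose only ring C stereocentre is C2. The alkene lets C2 relay its configuration: syn hydroboration on the face away from ring B (alkylborane 18) puts H on C4, so ring D ends cis to ring B, and puts O on C3 trans to both aryl groups (19). Oxidation to ketone 20 and reduction with a bulky hydride then turn C3 over to give 21. Direct cis functionalisation is not available, since the all-cis pattern corresponds to anti addition of H and OH across C3=C4. The precursor has one stereocentre instead of three; the forward steps need facial control by the C2 aryl group and a ketone that does not enolise before it is reduced.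

**17 from 16 (key disconnection).** The C3=C4 bond is cut by retro-metathesis to the diene 16, an aryl 1-arylallyl ether with an ortho 1-arylvinyl group. The classical neighbour, electrophilic substitution of a flavan-4-yl cation on catechin, would favour C8 and the 3,4-trans series. The metathesis makes no regiochemical or stereochemical demand and leaves C2 untouched. Ring C is opened to two terminal alkenes; the forward step has only to close a six-membered ring onto a hindered 1,1-diarylethene.

**16 from 14 via 15.** The C4=CH2 bond is traced to the diaryl ketone 15 (carbonyl methylenation) and the ketone to the diarylmethanol 14 (alcohol oxidation). This places the difficult C–C bond formation on an unhindered aldehyde instead of on a ketone. The forward steps are functional group changes on a fully protected substrate.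

**14 from 13 and 12.** The C4–C6 bond (upper numbering–lower numbering) is cut between the carbinol carbon and ring D, giving the C6 arylmagnesium reagent 13 and aldehyde 12. The position of the metal fixes the 4→6 connectivity without ambiguity, and the two halves of the molecule are joined late. The precursors are a monomeric catechin derivative and a small chiral aldehyde. The forward step needs a C6 organometallic in the presence of the C8 bromide.

**12 from 9 and 10 (via 11).** The O1–C2 bond is cut to the phenol 10 (as aryloxide 11) and the linear cinnamyl carbonate 9; an iridium-catalysed branched-selective allylic etherification sets C2. Doing this on the small aldehyde, and not on a late 2-(1-arylvinyl)phenol, means that the phenol needs no protecting group and the new stereocentre can be assayed and upgraded before the fragments are joined. Both precursors are achiral. The forward step must give the branched (S)-ether without later loss of configuration.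

**9 from 6 via 8 and 7.** The carbonate is cut back through allylic alcohol 8 and cinnamate 7 to aldehyde 6 (olefination, reduction, acylation); three routine steps.

**13 from 1 via 5, 4, 3 and 2.** The C6–Mg bond comes from the C6 iodide 5 by halogen–metal exchange. Iodide 5 is traced back through iodination (C6–I) to 4, O-benzylation at O3 to 3, bromination at C8 to 2, and phenol benzylation to (+)-catechin 1. Bromine goes first to the more reactive C8 and thereby directs iodine to C6; the heavier halogen then exchanges selectively. The ring F stereocentres are bought with 1.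

## Roads not taken

**Alternative 1:** The cut runs through ring F. Lower O1–C2 and C3–C4 are formed together when the ortho-hydroxybenzyl alcohol A2 (ring D already attached to a finished upper unit) is dehydrated to ortho-quinone methide reactivity and trapped by the E-enol acetate A3, giving A1.
- Merits: two bonds, a ring and both lower stereocentres arise in one step; the E geometry translates suprafacially into the 2,3-trans catechin relationship; the 4→6 connectivity is built into A2, so no halogen at C8 is needed and none has to be removed.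
- Weak points: the route discards the two stereocentres that (+)-catechin supplies and asks the distant upper unit to choose the face of the cycloaddition, for which no strong bias can be expected. The regiochemistry depends on the dialkoxyaryl donor of A3 outweighing its acetoxy group. The hardest part of the target, the all-cis ring C with its C4–aryl bond, is only moved into the synthesis of A2.
- Comparison: this road is better where the chosen plan is weakest in economy (halogenation at C8 and C6, and dehalogenation). The chosen plan sets against it the chiral pool for ring F (1 to 5) and a key step that attacks ring C itself.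

**Alternative 2:** The cut is O1–C8a of ring C. The acyclic alcohol A5, which carries all three upper stereocentres, is closed to A4 by displacement of the ortho bromide of ring A with Pd(OAc)2 and a bulky biaryl phosphine.
- Merits: the ring closure forms an aryl–oxygen bond and touches no stereocentre; the upper 3-oxygen is already benzylated, so no hydroboration, no enolisable ketone and no hydride reduction follow. In the security of the stereochemical end-game this road is better than the chosen plan, which must carry ketone 20.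
- Weak points: a contiguous syn,syn triad ending in a diarylmethine has to be built on an open chain with absolute control, three stereocontrolled events instead of one. The palladium alkoxide of a secondary benzylic alcohol has a β-hydrogen, so oxidation to the ketone with hydrodebromination competes with C–O bond formation at a crowded centre. The C8 chloride must survive palladium and is then harder to hydrogenolyse than a bromide; the silyl ether costs a further step.
- Comparison: the chosen plan creates only C2 by catalysis (step 8) and lets ring C relay it (steps 13 to 15), at the price of the enolisable ketone.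

**Alternative 3:** The cut removes three bonds of ring C (C4–C4a, C3–C4, O1–C2). Phenol A9, the catechin-6-carbaldehyde A7 and phenylboronic acid A10 are condensed to a boron-bridged adduct that releases ortho-quinone methide reactivity at C4, which adds the Z-enol acetate A8 to give A6.
- Merits: it is by far the shortest road; the whole upper unit, three bonds, a ring and three stereocentres, is assembled in one operation from three simple parts. The Z alkene gives 2,3-cis directly and the 3-oxygen arrives acylated, so no oxidation-state adjustment is needed.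
- Weak points: the only chirality present is in ring F of A7, remote from the reacting atoms, so the absolute sense of ring C is not controlled. The all-cis isomer requires one of several endo/exo and face combinations. Z-enol acetates of arylacetaldehydes are hard to obtain and keep geometrically pure. The regiochemical question of Alternative 1 recurs.
- Comparison: in step count and convergence this road is clearly better. The chosen plan sets against it a C2 configuration fixed by a chiral catalyst independently of the lower unit, followed by substrate-controlled steps of established types.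

Key step: step 12

## Route

Remarks on the chemistry:
- Abbreviations used in names: Bn = benzyl; Ar = 3,4-bis(benzyloxy)phenyl; Cat = (2R,3S)-3,5,7-tris(benzyloxy)-2-[3,4-bis(benzyloxy)phenyl]-8-bromochroman-6-yl (the protected, C8-brominated catechin unit bonded through C6).
- Assumption: the (Sa,Sc,Sc) enantiomer of the phosphoramidite ligand is taken to give the (S)-ether in step 8, following the usual sense of induction of this catalyst with heteroatom nucleophiles; should the first run show the opposite sense, the antipodal ligand is used.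

Step 1
Reactants: 1 (+)-catechin
Product: 2 (2R,3S)-5,7-bis(benzyloxy)-2-[3,4-bis(benzyloxy)phenyl]chroman-3-ol
Conditions: BnBr (4.4 equiv), K2CO3, DMF, 0 °C to rt, argon
Reagents that add atoms: benzyl bromide, BrCc1ccccc1
Why: Williamson etherification; K2CO3 deprotonates only the four phenols, so the secondary 3-OH stays free, and the mild base under argon should avoid C2 epimerisation and C-benzylation.

Step 2
Reactants: 2 (2R,3S)-5,7-bis(benzyloxy)-2-[3,4-bis(benzyloxy)phenyl]chroman-3-ol
Product: 3 (2R,3S)-8-bromo-5,7-bis(benzyloxy)-2-[3,4-bis(benzyloxy)phenyl]chroman-3-ol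
Conditions: NBS (1.0 equiv), CH2Cl2, −78 °C to 0 °C
Reagents that add atoms: N-bromosuccinimide, O=C1CCC(=O)N1Br
Why: Electrophilic aromatic bromination; in 5,7-dialkoxyflavans C8 is the most nucleophilic ring carbon, so one equivalent of NBS at low temperature should brominate C8 alone and thereby block it.

Step 3
Reactants: 3 (2R,3S)-8-bromo-5,7-bis(benzyloxy)-2-[3,4-bis(benzyloxy)phenyl]chroman-3-ol
Product: 4 (2R,3S)-3,5,7-tris(benzyloxy)-2-[3,4-bis(benzyloxy)phenyl]-8-bromochroman
Conditions: NaH, BnBr, n-Bu4NI (cat.), DMF, 0 °C to rt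
Reagents that add atoms: benzyl bromide, BrCc1ccccc1
Why: Williamson benzylation of the secondary alkoxide; the C3–O bond is not broken, no free phenol is present that could open ring F, and the aryl bromide is inert to NaH.

Step 4
Reactants: 4 (2R,3S)-3,5,7-tris(benzyloxy)-2-[3,4-bis(benzyloxy)phenyl]-8-bromochroman
Product: 5 (2R,3S)-3,5,7-tris(benzyloxy)-2-[3,4-bis(benzyloxy)phenyl]-8-bromo-6-iodochroman
Conditions: NIS (1.2 equiv), CF3CO2H (10 mol %), CH2Cl2/MeCN, 0 °C to rt, dark
Reagents that add atoms: N-iodosuccinimide, O=C1CCC(=O)N1I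
Why: Electrophilic aromatic iodination; with C8 blocked, C6 is the only ring D position left and is activated by two ortho benzyloxy groups and the para ring oxygen, whereas ring E and the benzyl rings are far less nucleophilic.

Step 5
Reactants: 6 3,4-bis(benzyloxy)benzaldehyde
Product: 7 ethyl (E)-3-[3,4-bis(benzyloxy)phenyl]acrylate
Conditions: (EtO)2P(O)CH2CO2Et, NaH, THF, 0 °C to rt
Reagents that add atoms: triethyl phosphonoacetate, CCOC(=O)CP(=O)(OCC)OCC
Why: Horner–Wadsworth–Emmons olefination of an aromatic aldehyde with a stabilised phosphonate should give the E-cinnamate.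

Step 6
Reactants: 7 ethyl (E)-3-[3,4-bis(benzyloxy)phenyl]acrylate
Product: 8 (E)-3-[3,4-bis(benzyloxy)phenyl]prop-2-en-1-ol
Conditions: i-Bu2AlH (2.2 equiv), CH2Cl2, −78 °C; aq. potassium sodium tartrate
Reagents that add atoms: none
Why: 1,2-Reduction of an α,β-unsaturated ester by i-Bu2AlH to the allylic alcohol; the alkene geometry is retained.

Step 7
Reactants: 8 (E)-3-[3,4-bis(benzyloxy)phenyl]prop-2-en-1-ol
Product: 9 (E)-3-[3,4-bis(benzyloxy)phenyl]allyl methyl carbonate
Conditions: ClCO2Me, pyridine, CH2Cl2, 0 °C
Reagents that add atoms: methyl chloroformate, COC(Cl)=O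
Why: O-Acylation of a primary allylic alcohol; the linear methyl carbonate is the standard electrophile for iridium-catalysed allylic substitution.

Step 8
Reactants: 9 (E)-3-[3,4-bis(benzyloxy)phenyl]allyl methyl carbonate; 10 4-(benzyloxy)-2-hydroxybenzaldehyde
Product: 12 (S)-4-(benzyloxy)-2-({1-[3,4-bis(benzyloxy)phenyl]prop-2-en-1-yl}oxy)benzaldehyde, via sodium 5-(benzyloxy)-2-formylphenoxide 11 (not isolated)
Conditions: 10 (1.5 equiv), NaH, THF, 0 °C; then 9, [Ir(cod)Cl]2 (2 mol %), (Sa,Sc,Sc)-O,O'-(1,1'-binaphthalene-2,2'-diyl)-N,N-bis(1-phenylethyl)phosphoramidite (4 mol %, pre-activated with n-PrNH2), THF, rt to 40 °C; stopped at full conversion of 9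
Reagents that add atoms: none
Why: Iridium-catalysed asymmetric allylic etherification with an aryloxide: ionisation of the carbonate gives an iridium allyl complex that the aryloxide attacks at the aryl-substituted terminus, so the branched ether forms and the cyclometalated phosphoramidite complex sets C2 as (S). The weakly basic, O-selective aryloxide leaves the aldehyde untouched.

Step 9
Reactants: 5 (2R,3S)-3,5,7-tris(benzyloxy)-2-[3,4-bis(benzyloxy)phenyl]-8-bromo-6-iodochroman; 12 (S)-4-(benzyloxy)-2-({1-[3,4-bis(benzyloxy)phenyl]prop-2-en-1-yl}oxy)benzaldehyde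
Product: 14 {4-(benzyloxy)-2-[((S)-1-Ar-allyl)oxy]phenyl}(Cat)methanol (both carbinol epimers), via arylmagnesium chloride 13 (not isolated)
Conditions: 5 (1.2 equiv), i-PrMgCl·LiCl (1.2 equiv), THF, −20 °C; then 12, −20 °C to rt; aq. NH4Cl
Reagents that add atoms: none
Why: Iodine–magnesium exchange is much faster at C–I than at C–Br on the same electron-rich ring and is helped by the two flanking benzyloxy groups, so the C6 Grignard reagent forms with the C8 bromide intact and adds to the unhindered aldehyde. The new carbinol centre is removed in step 10, so its configuration does not matter.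

Step 10
Reactants: 14 {4-(benzyloxy)-2-[((S)-1-Ar-allyl)oxy]phenyl}(Cat)methanol
Product: 15 {4-(benzyloxy)-2-[((S)-1-Ar-allyl)oxy]phenyl}(Cat)methanone
Conditions: Dess–Martin periodinane, NaHCO3, CH2Cl2, 0 °C to rt
Reagents that add atoms: none
Why: Dess–Martin oxidation of a doubly benzylic alcohol; the bicarbonate buffer protects the acid-sensitive carbinol and the 1-arylallyl aryl ether from ionisation.

Step 11
Reactants: 15 {4-(benzyloxy)-2-[((S)-1-Ar-allyl)oxy]phenyl}(Cat)methanone
Product: 16 (2R,3S)-6-(1-{4-(benzyloxy)-2-[((S)-1-Ar-allyl)oxy]phenyl}vinyl)-3,5,7-tris(benzyloxy)-2-[3,4-bis(benzyloxy)phenyl]-8-bromochroman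
Conditions: MePPh3Br (4 equiv), KN(SiMe3)2 (3.8 equiv), THF, 0 °C to 60 °C
Reagents that add atoms: methyltriphenylphosphonium bromide, C[P+](c1ccccc1)(c1ccccc1)c1ccccc1.[Br-]
Why: Wittig methylenation of a non-enolisable diaryl ketone; the phosphonium salt is kept in slight excess over the base so that only the ylide is present, which is too weak a base to deprotonate the allylic C2–H, so C2 should keep its configuration.

Step 12
Reactants: 16 (2R,3S)-6-(1-{4-(benzyloxy)-2-[((S)-1-Ar-allyl)oxy]phenyl}vinyl)-3,5,7-tris(benzyloxy)-2-[3,4-bis(benzyloxy)phenyl]-8-bromochroman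
Product: 17 (2R,3S)-6-{(S)-7-(benzyloxy)-2-[3,4-bis(benzyloxy)phenyl]-2H-chromen-4-yl}-3,5,7-tris(benzyloxy)-2-[3,4-bis(benzyloxy)phenyl]-8-bromochroman
Conditions: second-generation Grubbs catalyst RuCl2(=CHPh)(PCy3)(H2IMes) (10 mol %), 1,4-benzoquinone (20 mol %), toluene (0.005 M), 70 °C, argon sparge
Reagents that add atoms: none
Why: Ring-closing olefin metathesis of an aryl 1-arylallyl ether onto an ortho 1-arylvinyl group, the known route from O-allyl-2-vinylphenols to 2H-chromenes and 4-aryl-2H-chromenes. The ruthenium benzylidene exchanges first with the monosubstituted allyl terminus, because the 1,1-diarylethene is too hindered to load or to homodimerise, giving a C3 alkylidene and styrene. This alkylidene adds [2+2] across C4=CH2 with ruthenium on the unsubstituted CH2, and cycloreversion of the ruthenacyclobutane forms the C3=C4 bond and a ruthenium methylidene that carries the chain and ends as ethene. Ring C closes as a six-membered ring with an endocyclic double bond, the reacting carbons being held together by ring A and the O1–C2 link so that no other ring size is possible. No stereocentre is formed; C2 (S) is not involved, and 1,4-benzoquinone suppresses ruthenium hydride-mediated double-bond migration that would destroy it in 16 (to an enol ether) or in 17 (to the 4H-chromene). The selectivity needed is ring closure over cross-metathesis at the allyl terminus: high dilution, removal of ethene and the inertness of the diarylethene towards intermolecular reaction secure it, and any allyl–allyl dimer re-enters the cycle because that metathesis is reversible. The trisubstituted styrene-type product is too hindered to reopen, so closure is effectively irreversible. The aryl bromide, benzyl ethers and aryl ether are inert to the catalyst.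

Step 13
Reactants: 17 (2R,3S)-6-{(S)-7-(benzyloxy)-2-[3,4-bis(benzyloxy)phenyl]-2H-chromen-4-yl}-3,5,7-tris(benzyloxy)-2-[3,4-bis(benzyloxy)phenyl]-8-bromochroman
Product: 19 (2R,3S,4S)-7-(benzyloxy)-2-Ar-4-(Cat)chroman-3-ol (2,3-trans and 3,4-trans), via C3-alkylborane 18 (not isolated)
Conditions: BH3·THF (4 equiv), THF, 0 °C to rt; then 3 M NaOH, 30% H2O2, 0 °C to rt
Reagents that add atoms: hydrogen peroxide, OO
Why: Hydroboration–oxidation of a flav-3-ene, a known entry to 2,3-trans-flavan-3-ols: boron goes to the less substituted C3 and hydrogen to the diaryl-substituted C4 in a syn addition on the face away from the C2 aryl group. C4–H thus becomes trans to ring B (ring D cis to ring B, 4S) and the C3 oxygen, introduced with retention, is trans to both aryl groups.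

Step 14
Reactants: 19 (2R,3S,4S)-7-(benzyloxy)-2-Ar-4-(Cat)chroman-3-ol
Product: 20 (2R,4S)-7-(benzyloxy)-2-Ar-4-(Cat)chroman-3-one (2,4-cis)
Conditions: Dess–Martin periodinane, NaHCO3, CH2Cl2, 0 °C to rt; used crude without chromatography
Reagents that add atoms: none
Why: Dess–Martin oxidation of flavan-3-ols to flavan-3-ones is established and runs under buffered, near-neutral conditions, which should leave the enolisable C2–H and C4–H alone; the ketone is carried on at once.

Step 15
Reactants: 20 (2R,4S)-7-(benzyloxy)-2-Ar-4-(Cat)chroman-3-one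
Product: 21 (2R,3R,4S)-7-(benzyloxy)-2-Ar-4-(Cat)chroman-3-ol (all-cis)
Conditions: LiBH(s-Bu)3 (1.5 equiv), THF, −78 °C; aq. NH4Cl
Reagents that add atoms: none
Why: Reduction of a flavan-3-one by a bulky trialkylborohydride, the known way from the catechin to the epicatechin series: hydride approaches from the face away from the quasi-equatorial C2 and C4 aryl groups and gives the axial 3-OH cis to both (3R). The low temperature should make reduction faster than enolisation.

Step 16
Reactants: 21 (2R,3R,4S)-7-(benzyloxy)-2-Ar-4-(Cat)chroman-3-ol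
Product: 22 (2R,3R,4S)-2-(3,4-dihydroxyphenyl)-4-[(2R,3S)-2-(3,4-dihydroxyphenyl)-3,5,7-trihydroxychroman-6-yl]chroman-3,7-diol
Conditions: H2 (1 atm), Pd(OH)2/C (20 wt %), Et3N (2 equiv), THF/MeOH/H2O, rt
Reagents that add atoms: none
Why: Catalytic hydrogenolysis cleaves the eight benzyl ethers and reduces the C8–Br bond in one operation; Et3N takes up the HBr so that the acid-labile interflavan and C2–O1 bonds are not ionised, and no stereocentre is touched.

## Compound list

1 | (+)-catechin, (2R,3S)-2-(3,4-dihydroxyphenyl)chroman-3,5,7-triol | O[C@H]1Cc2c(O)cc(O)cc2O[C@@H]1c1ccc(O)c(O)c1 | starting material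
2 | (2R,3S)-5,7-bis(benzyloxy)-2-[3,4-bis(benzyloxy)phenyl]chroman-3-ol | O[C@H]1Cc2c(OCc3ccccc3)cc(OCc3ccccc3)cc2O[C@@H]1c1ccc(OCc2ccccc2)c(OCc2ccccc2)c1 | intermediate
3 | (2R,3S)-8-bromo-5,7-bis(benzyloxy)-2-[3,4-bis(benzyloxy)phenyl]chroman-3-ol | O[C@H]1Cc2c(OCc3ccccc3)cc(OCc3ccccc3)c(Br)c2O[C@@H]1c1ccc(OCc2ccccc2)c(OCc2ccccc2)c1 | intermediate
4 | (2R,3S)-3,5,7-tris(benzyloxy)-2-[3,4-bis(benzyloxy)phenyl]-8-bromochroman | c1ccccc1CO[C@H]1Cc2c(OCc3ccccc3)cc(OCc3ccccc3)c(Br)c2O[C@@H]1c1ccc(OCc2ccccc2)c(OCc2ccccc2)c1 | intermediate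
5 | (2R,3S)-3,5,7-tris(benzyloxy)-2-[3,4-bis(benzyloxy)phenyl]-8-bromo-6-iodochroman | c1ccccc1CO[C@H]1Cc2c(OCc3ccccc3)c(I)c(OCc3ccccc3)c(Br)c2O[C@@H]1c1ccc(OCc2ccccc2)c(OCc2ccccc2)c1 | intermediate
6 | 3,4-bis(benzyloxy)benzaldehyde | O=Cc1ccc(OCc2ccccc2)c(OCc2ccccc2)c1 | starting material
7 | ethyl (E)-3-[3,4-bis(benzyloxy)phenyl]acrylate | CCOC(=O)/C=C/c1ccc(OCc2ccccc2)c(OCc2ccccc2)c1 | intermediate
8 | (E)-3-[3,4-bis(benzyloxy)phenyl]prop-2-en-1-ol | OC/C=C/c1ccc(OCc2ccccc2)c(OCc2ccccc2)c1 | intermediate
9 | (E)-3-[3,4-bis(benzyloxy)phenyl]allyl methyl carbonate | COC(=O)OC/C=C/c1ccc(OCc2ccccc2)c(OCc2ccccc2)c1 | intermediate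
10 | 4-(benzyloxy)-2-hydroxybenzaldehyde | O=Cc1ccc(OCc2ccccc2)cc1O | starting material
11 | sodium 5-(benzyloxy)-2-formylphenoxide (not isolated) | [Na+].[O-]c1cc(OCc2ccccc2)ccc1C=O | intermediate
12 | (S)-4-(benzyloxy)-2-({1-[3,4-bis(benzyloxy)phenyl]prop-2-en-1-yl}oxy)benzaldehyde | O=Cc1ccc(OCc2ccccc2)cc1O[C@H](c1ccc(OCc2ccccc2)c(OCc2ccccc2)c1)C=C | intermediate
13 | [(2R,3S)-3,5,7-tris(benzyloxy)-2-(3,4-bis(benzyloxy)phenyl)-8-bromochroman-6-yl]magnesium chloride, as its LiCl complex (not isolated) | c1ccccc1CO[C@H]1Cc2c(OCc3ccccc3)c([Mg]Cl)c(OCc3ccccc3)c(Br)c2O[C@@H]1c1ccc(OCc2ccccc2)c(OCc2ccccc2)c1 | intermediate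
14 | {4-(benzyloxy)-2-[((S)-1-(3,4-bis(benzyloxy)phenyl)allyl)oxy]phenyl}[(2R,3S)-3,5,7-tris(benzyloxy)-2-(3,4-bis(benzyloxy)phenyl)-8-bromochroman-6-yl]methanol, both carbinol epimers | OC(c1ccc(OCc2ccccc2)cc1O[C@H](c1ccc(OCc2ccccc2)c(OCc2ccccc2)c1)C=C)c1c(OCc2ccccc2)c(Br)c2c(c1OCc1ccccc1)C[C@H](OCc1ccccc1)[C@@H](c1ccc(OCc3ccccc3)c(OCc3ccccc3)c1)O2 | intermediate
15 | {4-(benzyloxy)-2-[((S)-1-(3,4-bis(benzyloxy)phenyl)allyl)oxy]phenyl}[(2R,3S)-3,5,7-tris(benzyloxy)-2-(3,4-bis(benzyloxy)phenyl)-8-bromochroman-6-yl]methanone | O=C(c1ccc(OCc2ccccc2)cc1O[C@H](c1ccc(OCc2ccccc2)c(OCc2ccccc2)c1)C=C)c1c(OCc2ccccc2)c(Br)c2c(c1OCc1ccccc1)C[C@H](OCc1ccccc1)[C@@H](c1ccc(OCc3ccccc3)c(OCc3ccccc3)c1)O2 | intermediate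
16 | (2R,3S)-6-(1-{4-(benzyloxy)-2-[((S)-1-(3,4-bis(benzyloxy)phenyl)allyl)oxy]phenyl}vinyl)-3,5,7-tris(benzyloxy)-2-[3,4-bis(benzyloxy)phenyl]-8-bromochroman | C=C(c1ccc(OCc2ccccc2)cc1O[C@H](c1ccc(OCc2ccccc2)c(OCc2ccccc2)c1)C=C)c1c(OCc2ccccc2)c(Br)c2c(c1OCc1ccccc1)C[C@H](OCc1ccccc1)[C@@H](c1ccc(OCc3ccccc3)c(OCc3ccccc3)c1)O2 | intermediate
17 | (2R,3S)-6-{(S)-7-(benzyloxy)-2-[3,4-bis(benzyloxy)phenyl]-2H-chromen-4-yl}-3,5,7-tris(benzyloxy)-2-[3,4-bis(benzyloxy)phenyl]-8-bromochroman | c1ccccc1COc1ccc2c(c1)O[C@H](c1ccc(OCc3ccccc3)c(OCc3ccccc3)c1)C=C2c1c(OCc3ccccc3)c(Br)c2c(c1OCc1ccccc1)C[C@H](OCc1ccccc1)[C@@H](c1ccc(OCc3ccccc3)c(OCc3ccccc3)c1)O2 | intermediate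
18 | C3-alkylborane of 17 (BH2 on upper C3; boron and C4–H on the face opposite both aryl groups; not isolated) | c1ccccc1COc1ccc2c(c1)O[C@H](c1ccc(OCc3ccccc3)c(OCc3ccccc3)c1)[C@@H](B)[C@@H]2c1c(OCc3ccccc3)c(Br)c2c(c1OCc1ccccc1)C[C@H](OCc1ccccc1)[C@@H](c1ccc(OCc3ccccc3)c(OCc3ccccc3)c1)O2 | intermediate
19 | (2R,3S,4S)-7-(benzyloxy)-2-[3,4-bis(benzyloxy)phenyl]-4-[(2R,3S)-3,5,7-tris(benzyloxy)-2-(3,4-bis(benzyloxy)phenyl)-8-bromochroman-6-yl]chroman-3-ol (2,3-trans, 3,4-trans) | c1ccccc1COc1ccc2c(c1)O[C@H](c1ccc(OCc3ccccc3)c(OCc3ccccc3)c1)[C@@H](O)[C@@H]2c1c(OCc3ccccc3)c(Br)c2c(c1OCc1ccccc1)C[C@H](OCc1ccccc1)[C@@H](c1ccc(OCc3ccccc3)c(OCc3ccccc3)c1)O2 | intermediate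
20 | (2R,4S)-7-(benzyloxy)-2-[3,4-bis(benzyloxy)phenyl]-4-[(2R,3S)-3,5,7-tris(benzyloxy)-2-(3,4-bis(benzyloxy)phenyl)-8-bromochroman-6-yl]chroman-3-one (2,4-cis) | c1ccccc1COc1ccc2c(c1)O[C@H](c1ccc(OCc3ccccc3)c(OCc3ccccc3)c1)C(=O)[C@@H]2c1c(OCc3ccccc3)c(Br)c2c(c1OCc1ccccc1)C[C@H](OCc1ccccc1)[C@@H](c1ccc(OCc3ccccc3)c(OCc3ccccc3)c1)O2 | intermediate
21 | (2R,3R,4S)-7-(benzyloxy)-2-[3,4-bis(benzyloxy)phenyl]-4-[(2R,3S)-3,5,7-tris(benzyloxy)-2-(3,4-bis(benzyloxy)phenyl)-8-bromochroman-6-yl]chroman-3-ol (all-cis) | c1ccccc1COc1ccc2c(c1)O[C@H](c1ccc(OCc3ccccc3)c(OCc3ccccc3)c1)[C@H](O)[C@@H]2c1c(OCc3ccccc3)c(Br)c2c(c1OCc1ccccc1)C[C@H](OCc1ccccc1)[C@@H](c1ccc(OCc3ccccc3)c(OCc3ccccc3)c1)O2 | intermediate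
22 | (2R,3R,4S)-2-(3,4-dihydroxyphenyl)-4-[(2R,3S)-2-(3,4-dihydroxyphenyl)-3,5,7-trihydroxychroman-6-yl]chroman-3,7-diol (CNP0141631.2) | Oc1ccc2c(c1)O[C@H](c1ccc(O)c(O)c1)[C@H](O)[C@@H]2c1c(O)cc2c(c1O)C[C@H](O)[C@@H](c1ccc(O)c(O)c1)O2 | target

## Step count and risks

Total step count: 16.
Longest linear sequence: 12 steps (steps 1 to 4 and 9 to 16 from 1; the branch from 6 through steps 5 to 8 and 9 to 16 is equally long).

Least certain steps:

**Step 12 (key step).** The cycloaddition of the C3 ruthenium alkylidene onto the 1,1-diarylethene may be too slow, because the ring D aryl group is twisted out of the alkene plane and its two benzyloxy groups shield both faces. Cross-metathesis at the allyl terminus, or ruthenium hydride-induced migration of the allyl double bond with loss of the C2 stereocentre, could then take over. Fallback: set out from ketone 15 and close the same C3=C4 bond by carbonyl–olefin metathesis with a stoichiometric amount of Mo(=CHCMe2Ph)(=N-2,6-i-Pr2C6H3)[OC(CF3)2Me]2. The molybdenum alkylidene exchanges with the allyl terminus and then olefinates the C4 ketone irreversibly, with a molybdenum oxo complex as the sink, so the hindered alkene–alkene step is avoided. The fallback makes no new isolated compound (F0) and returns to the route at 17.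

**Step 8.** The 2-formylaryloxide is a better leaving group than a simple aryloxide and the dialkoxyphenyl group stabilises the allyl complex, so the branched ether may re-ionise on the catalyst, with erosion of enantiomeric purity and drift to the linear ether; the chelated aryloxide may also attack slowly. Fallback: move the etherification to a late, electron-rich phenol. Setting out from 10, MOMCl and i-Pr2NEt give 4-(benzyloxy)-2-(methoxymethoxy)benzaldehyde F1. Addition of the Grignard reagent 13 (from 5) gives the MOM-protected diarylmethanol F2, Dess–Martin oxidation gives the MOM-protected diaryl ketone F3, and Wittig methylenation gives the MOM-protected 1,1-diarylethene F4. Aqueous HCl in THF then frees the 2-(1-arylvinyl)phenol F5. Iridium-catalysed etherification of the sodium salt of F5 with 9 under the conditions of step 8 comes back to the route at 16.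

**Step 11.** Attack of the ylide on the carbonyl carbon, which is flanked by three ortho alkoxy groups and is electron-rich, may be slow, and prolonged heating with base invites migration of the allyl double bond. Fallback: setting out from 15, addition of MeLi in the presence of CeCl3 (THF, −78 °C) gives the tertiary diarylmethylcarbinol F6. Dehydration with the Burgess reagent, or with MsCl and Et3N, under non-acidic conditions comes back to the route at 16.

**Step 13.** Hydroboration of the crowded trisubstituted alkene may be sluggish, borane may fail to distinguish the two faces, or the C3 borane, which lies anti-periplanar to the C2–O1 bond, may undergo β-elimination with opening of ring C. Fallback: reach the ketone oxidation level without a borane and set C4 under thermodynamic control. Setting out from 17, dimethyldioxirane gives the 3,4-epoxide F7, on the face opposite the C2 aryl group. BF3·OEt2 promotes a Meinwald rearrangement by 1,2-hydride shift to the bis-benzylic C4 cation and gives the 2,4-trans ketone F8. A weak amine base (Et3N, or DBU at low temperature) epimerises the more acidic, doubly benzylic C4–H towards the 2,4-cis ketone, in which both aryl groups are quasi-equatorial; this comes back to the route at 20. An epoxide formed on the other face would rearrange to 20 directly, so both faces converge.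

**Step 15.** Enolisation of ketone 20 towards the doubly benzylic C4 (or towards C2) before or during reduction would scramble these centres, and hydride delivery from the face of the aryl groups would return the 2,3-trans alcohol. Fallback: invert C3 without passing through the ketone. Setting out from 19, a Mitsunobu reaction (4-nitrobenzoic acid, PPh3, diisopropyl azodicarboxylate, toluene) gives the all-cis 3-O-(4-nitrobenzoate) F9 by SN2 displacement, and K2CO3 in MeOH/THF cleaves the ester and comes back to the route at 21.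

## Further compounds

F0 | step 12 | none | none
F1 | step 8 | 4-(benzyloxy)-2-(methoxymethoxy)benzaldehyde | O=Cc1ccc(OCc2ccccc2)cc1OCOC
F2 | step 8 | [4-(benzyloxy)-2-(methoxymethoxy)phenyl][(2R,3S)-3,5,7-tris(benzyloxy)-2-(3,4-bis(benzyloxy)phenyl)-8-bromochroman-6-yl]methanol, both carbinol epimers | OC(c1ccc(OCc2ccccc2)cc1OCOC)c1c(OCc2ccccc2)c(Br)c2c(c1OCc1ccccc1)C[C@H](OCc1ccccc1)[C@@H](c1ccc(OCc3ccccc3)c(OCc3ccccc3)c1)O2
F3 | step 8 | [4-(benzyloxy)-2-(methoxymethoxy)phenyl][(2R,3S)-3,5,7-tris(benzyloxy)-2-(3,4-bis(benzyloxy)phenyl)-8-bromochroman-6-yl]methanone | O=C(c1ccc(OCc2ccccc2)cc1OCOC)c1c(OCc2ccccc2)c(Br)c2c(c1OCc1ccccc1)C[C@H](OCc1ccccc1)[C@@H](c1ccc(OCc3ccccc3)c(OCc3ccccc3)c1)O2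
F4 | step 8 | (2R,3S)-6-{1-[4-(benzyloxy)-2-(methoxymethoxy)phenyl]vinyl}-3,5,7-tris(benzyloxy)-2-[3,4-bis(benzyloxy)phenyl]-8-bromochroman | C=C(c1ccc(OCc2ccccc2)cc1OCOC)c1c(OCc2ccccc2)c(Br)c2c(c1OCc1ccccc1)C[C@H](OCc1ccccc1)[C@@H](c1ccc(OCc3ccccc3)c(OCc3ccccc3)c1)O2
F5 | step 8 | 5-(benzyloxy)-2-{1-[(2R,3S)-3,5,7-tris(benzyloxy)-2-(3,4-bis(benzyloxy)phenyl)-8-bromochroman-6-yl]vinyl}phenol | C=C(c1ccc(OCc2ccccc2)cc1O)c1c(OCc2ccccc2)c(Br)c2c(c1OCc1ccccc1)C[C@H](OCc1ccccc1)[C@@H](c1ccc(OCc3ccccc3)c(OCc3ccccc3)c1)O2
F6 | step 11 | 1-{4-(benzyloxy)-2-[((S)-1-(3,4-bis(benzyloxy)phenyl)allyl)oxy]phenyl}-1-[(2R,3S)-3,5,7-tris(benzyloxy)-2-(3,4-bis(benzyloxy)phenyl)-8-bromochroman-6-yl]ethan-1-ol, both carbinol epimers | CC(O)(c1ccc(OCc2ccccc2)cc1O[C@H](c1ccc(OCc2ccccc2)c(OCc2ccccc2)c1)C=C)c1c(OCc2ccccc2)c(Br)c2c(c1OCc1ccccc1)C[C@H](OCc1ccccc1)[C@@H](c1ccc(OCc3ccccc3)c(OCc3ccccc3)c1)O2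
F7 | step 13 | 3,4-epoxide of 17, oxygen on the face opposite the C2 aryl group | c1ccccc1COc1ccc2c(c1)O[C@H](c1ccc(OCc3ccccc3)c(OCc3ccccc3)c1)[C@H]3O[C@@]23c1c(OCc3ccccc3)c(Br)c2c(c1OCc1ccccc1)C[C@H](OCc1ccccc1)[C@@H](c1ccc(OCc3ccccc3)c(OCc3ccccc3)c1)O2
F8 | step 13 | (2R,4R)-7-(benzyloxy)-2-[3,4-bis(benzyloxy)phenyl]-4-[(2R,3S)-3,5,7-tris(benzyloxy)-2-(3,4-bis(benzyloxy)phenyl)-8-bromochroman-6-yl]chroman-3-one (2,4-trans) | c1ccccc1COc1ccc2c(c1)O[C@H](c1ccc(OCc3ccccc3)c(OCc3ccccc3)c1)C(=O)[C@H]2c1c(OCc3ccccc3)c(Br)c2c(c1OCc1ccccc1)C[C@H](OCc1ccccc1)[C@@H](c1ccc(OCc3ccccc3)c(OCc3ccccc3)c1)O2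
F9 | step 15 | all-cis 3-O-(4-nitrobenzoyl) derivative of 21 | c1ccccc1COc1ccc2c(c1)O[C@H](c1ccc(OCc3ccccc3)c(OCc3ccccc3)c1)[C@H](OC(=O)c1ccc(cc1)[N+](=O)[O-])[C@@H]2c1c(OCc3ccccc3)c(Br)c2c(c1OCc1ccccc1)C[C@H](OCc1ccccc1)[C@@H](c1ccc(OCc3ccccc3)c(OCc3ccccc3)c1)O2
A1 | alternative 1 | octa-O-benzyl dimer with lower 3-O-acetate | c1ccccc1COc1ccc2c(c1)O[C@H](c1ccc(OCc3ccccc3)c(OCc3ccccc3)c1)[C@H](OCc1ccccc1)[C@@H]2c1c(OCc3ccccc3)cc2c(c1OCc1ccccc1)C[C@H](OC(C)=O)[C@@H](c1ccc(OCc3ccccc3)c(OCc3ccccc3)c1)O2
A2 | alternative 1 | all-cis upper unit bearing at C4 a 2,6-bis(benzyloxy)-4-hydroxy-3-(hydroxymethyl)phenyl group | c1ccccc1COc1ccc2c(c1)O[C@H](c1ccc(OCc3ccccc3)c(OCc3ccccc3)c1)[C@H](OCc1ccccc1)[C@@H]2c1c(OCc3ccccc3)cc(O)c(CO)c1OCc1ccccc1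
A3 | alternative 1 | (E)-2-[3,4-bis(benzyloxy)phenyl]ethenyl acetate | CC(=O)O/C=C/c1ccc(OCc2ccccc2)c(OCc2ccccc2)c1
A4 | alternative 2 | all-cis octa-O-benzyl 8-chloro 3-O-TBS dimer | c1ccccc1COc1ccc2c(c1)O[C@H](c1ccc(OCc3ccccc3)c(OCc3ccccc3)c1)[C@H](OCc1ccccc1)[C@@H]2c1c(OCc3ccccc3)c(Cl)c2c(c1OCc1ccccc1)C[C@H](O[Si](C)(C)C(C)(C)C)[C@@H](c1ccc(OCc3ccccc3)c(OCc3ccccc3)c1)O2
A5 | alternative 2 | acyclic 1,3-diaryl-3-(catechin-6-yl)propane-1,2-diol 2-benzyl ether with an ortho bromide on ring A and a free benzylic 1-OH | O[C@H](c1ccc(OCc2ccccc2)c(OCc2ccccc2)c1)[C@H](OCc1ccccc1)[C@@H](c1ccc(OCc2ccccc2)cc1Br)c1c(OCc2ccccc2)c(Cl)c2c(c1OCc1ccccc1)C[C@H](O[Si](C)(C)C(C)(C)C)[C@@H](c1ccc(OCc3ccccc3)c(OCc3ccccc3)c1)O2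
A6 | alternative 3 | all-cis hepta-O-benzyl 3,3'-di-O-acetyl 8-bromo dimer | c1ccccc1COc1ccc2c(c1)O[C@H](c1ccc(OCc3ccccc3)c(OCc3ccccc3)c1)[C@H](OC(C)=O)[C@@H]2c1c(OCc3ccccc3)c(Br)c2c(c1OCc1ccccc1)C[C@H](OC(C)=O)[C@@H](c1ccc(OCc3ccccc3)c(OCc3ccccc3)c1)O2
A7 | alternative 3 | (2R,3S)-3-acetoxy-5,7-bis(benzyloxy)-2-[3,4-bis(benzyloxy)phenyl]-8-bromochroman-6-carbaldehyde | O=Cc1c(OCc2ccccc2)c(Br)c2c(c1OCc1ccccc1)C[C@H](OC(C)=O)[C@@H](c1ccc(OCc3ccccc3)c(OCc3ccccc3)c1)O2
A8 | alternative 3 | (Z)-2-[3,4-bis(benzyloxy)phenyl]ethenyl acetate | CC(=O)O/C=C\c1ccc(OCc2ccccc2)c(OCc2ccccc2)c1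
A9 | alternative 3 | 3-(benzyloxy)phenol | Oc1cccc(OCc2ccccc2)c1
A10 | alternative 3 | phenylboronic acid | OB(O)c1ccccc1
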